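**Plan**

- Late cuts: the C19 ester is cut at the acyl C–O bond and at the cinnamate C=C (Z-selective Horner–Wadsworth–Emmons); the 13(16),14-diene is cut to a terminal alkyne plus ethylene; the 7α,8α-diol goes back to a Δ7 alkene and that to a Δ5-en-7-one.
- Ring B is cut at C6–C7 and C9–C10 into a 10-carbon ring A ene unit (exocyclic C6H2=C5, only allylic hydrogen on C10, C4 quaternary centre in place) and an 8-carbon (E)-enoyl chloride (acyl C7, C8=C9, C17, alkyne-masked side chain).
- Enabling feature: the oxygenated C7 lies between C6 and the C8–C9 unit. One acyl carbon can acylate C6 in an ene-type step that moves the alkene to C5=C10, and then, as an enone, offers C9 to C10.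
- Forward order: ring A and the acid chloride are made separately, ring B is closed in one operation, then 5α-H and 7α-OH, Δ7, the diol, the C19 alcohol, the diene and the ester follow.
- Stereochemistry: C4 from an auxiliary-controlled methylation; C9 and C10 in the key step; C5 by axial protonation in a dissolving-metal reduction; C7 and C8 together by α-face syn-dihydroxylation; the Z-alkene from a diaryl phosphonate olefination.

Key step: step 8

Remark: labdane numbering is used for the bicyclic compounds (ring A = C1–C5 and C10; ring B = C5–C10; C17 on C8; C18 and C19 on C4; C20 on C10; side chain C11–C16 on C9). β is the face of the C10 methyl; in every bicyclic compound C19 is β and the C4 methyl is α.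

Assumption: the lithiated enamine in step 2 is taken to be methylated on the face that gives the (1S) keto ester; if the sense is the opposite, L-valine tert-butyl ester is used instead.

**Route**

Step 1
Reactants: 1 ethyl 2-oxocyclohexane-1-carboxylate; 2 D-valine tert-butyl ester
Product: 3 ethyl 2-{[(2R)-1-tert-butoxy-3-methyl-1-oxobutan-2-yl]amino}cyclohex-1-ene-1-carboxylate
Conditions: BF3·OEt2 (cat.), toluene, reflux, azeotropic removal of water
Reagents that add atoms: none
Why: Condensation of a β-keto ester with a primary amine should give the hydrogen-bonded enamino ester (enamine formation); no new stereocentre is made.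

Step 2
Reactants: 3
Product: 5 ethyl (1S)-1-methyl-2-oxocyclohexane-1-carboxylate, via methylated imine 4 (not isolated)
Conditions: LiN(iPr)2, toluene/hexamethylphosphoramide, −78 °C; MeI, −78 to −40 °C; then aq. AcOH/NaOAc, rt
Reagents that add atoms: methyl iodide (CI); water (O)
Why: Auxiliary-controlled asymmetric α-alkylation of a chiral lithio-enamine, in which lithium chelated by the valine ester should shield one face so that methyl iodide sets the quaternary centre (labdane C4); imine hydrolysis then frees the keto ester and returns 2.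

Step 3
Reactants: 5
Product: 6 ethyl (1S,3RS)-1,3-dimethyl-2-oxocyclohexane-1-carboxylate
Conditions: LiN(iPr)2, THF, −78 °C; MeI, −78 to 0 °C
Reagents that add atoms: methyl iodide (CI)
Why: Enolate alkylation at the only enolisable α-carbon; the new centre (labdane C10) forms as a mixture, which does not matter because it becomes sp2 in step 8.

Step 4
Reactants: 6
Product: 7 ethyl (1S,3RS)-1,3-dimethyl-2-methylidenecyclohexane-1-carboxylate
Conditions: Ph3PCH3Br, KN(SiMe3)2, toluene, 0 to 90 °C
Reagents that add atoms: methyltriphenylphosphonium bromide (C[P+](c1ccccc1)(c1ccccc1)c1ccccc1.[Br-])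
Why: Wittig methylenation of a hindered ketone with the unstabilised ylide at raised temperature should give the exocyclic alkene (C6); the quaternary centre cannot epimerise.

Step 5
Reactants: 8 pent-4-yn-1-ol
Product: 10 ethyl (2E)-2-methylhept-2-en-6-ynoate, via pent-4-ynal 9 (not isolated)
Conditions: 2,2,6,6-tetramethylpiperidin-1-oxyl (cat.), PhI(OAc)2, CH2Cl2, rt; then Ph3P=C(CH3)CO2Et, rt
Reagents that add atoms: ethyl 2-(triphenyl-λ5-phosphanylidene)propanoate (CCOC(=O)C(C)=P(c1ccccc1)(c1ccccc1)c1ccccc1)
Why: Nitroxyl-catalysed alcohol oxidation followed in the same flask by a Wittig reaction with a stabilised ylide, which should give the (E)-trisubstituted enoate.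

Step 6
Reactants: 10
Product: 11 (2E)-2-methylhept-2-en-6-ynoic acid
Conditions: LiOH, THF/MeOH/H2O, rt; then aq. HCl
Reagents that add atoms: lithium hydroxide ([Li+].[OH-])
Why: Ester saponification; the (E)-alkene and the alkyne are not affected.

Step 7
Reactants: 11
Product: 12 (2E)-2-methylhept-2-en-6-ynoyl chloride
Conditions: (COCl)2, N,N-dimethylformamide (cat.), CH2Cl2, 0 °C to rt; concentrated and used crude
Reagents that add atoms: oxalyl chloride (ClC(=O)C(=O)Cl)
Why: Acid chloride formation through the chloroiminium catalyst.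

Step 8
Reactants: 7 ethyl (1S,3RS)-1,3-dimethyl-2-methylidenecyclohexane-1-carboxylate; 12 (2E)-2-methylhept-2-en-6-ynoyl chloride
Product: 14 ethyl 7-oxo-15,16-dinorlabd-5-en-13-yn-19-oate (8α-methyl; 9α-H; 10β-methyl), via β,γ-unsaturated ketone 13 (not isolated)
Conditions: EtAlCl2 (3 equiv), CH2Cl2, −78 °C to rt; aqueous work-up; then 1,8-diazabicyclo[5.4.0]undec-7-ene (cat.), CH2Cl2, rt
Reagents that add atoms: none
Why: Proposed new method: EtAlCl2 should turn 12 into an acylium-type complex that attacks the exocyclic CH2 (C6) of 7 with ene-type loss of the only allylic hydrogen (on C10) to give 13, whose tetrasubstituted C5=C10 alkene then adds through C10 to the β-carbon C9 of the aluminium-complexed enone, the C5 cation losing a C6 proton to give the dienolate of 14. The closest known reactions are the alkylaluminium-chloride-mediated acylation of 1,1-disubstituted alkenes with acid chlorides and Lewis-acid-promoted intramolecular ene or cation–olefin additions to enones; their coupling into one [3+3] annulation is the new element. Ring B closes in a 6-endo-trig mode, since both C5=C10 and C8=C9 lie in the forming ring and only the s-trans enone lets C10 reach C9. For C9 and C10, the single sp3 tether atom C6 and the (E)-enone geometry should place H-9 anti to the C10 methyl; for C10 relative to C4, the enone should approach the face away from the aluminium-complexed ester; C8 is set by base equilibration to the equatorial 8α-methyl epimer. The step needs acylation at C6, six- over five-membered closure and closure faster than conjugation of 13 to a divinyl ketone (which would open a Nazarov path); the accessible terminal CH2, the crowding that a quaternary C5 next to quaternary C4 would cause, and the aprotic proton-scavenging Lewis acid should secure these.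

Step 9
Reactants: 14
Product: 16 ethyl 7α-hydroxy-15,16-dinorlabd-13-yn-19-oate (5α-H; 8α-methyl; 9α-H; 10β-methyl), via saturated ketone 15 (not isolated)
Conditions: Li, NH3(l)/THF, −78 °C (alkyne carried as its lithium acetylide); NH4Cl; NH3 evaporated; then LiBH(sec-Bu)3, THF, −78 °C; aq. NH4Cl
Reagents that add atoms: none
Why: Birch-type enone reduction, in which axial α-face protonation of the C5 carbanion should give the trans-fused ketone, followed by equatorial attack of the bulky borohydride on C7 to give the axial 7α-alcohol.

Step 10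
Reactants: 16
Product: 17 ethyl 15,16-dinorlabd-7-en-13-yn-19-oate (5α-H; 9α-H; 10β-methyl)
Conditions: Ph2S[OC(CF3)2Ph]2, CH2Cl2, 0 °C to rt
Reagents that add atoms: none
Why: Anti-periplanar dehydration of the axial alkoxysulfonium intermediate; of the two trans-diaxial hydrogens (H-8β and H-6β), loss of the tertiary H-8β should give the more substituted Δ7 alkene.

Step 11
Reactants: 17
Product: 18 ethyl 7α,8α-dihydroxy-15,16-dinorlabd-13-yn-19-oate (5α-H; 8β-methyl; 9α-H; 10β-methyl)
Conditions: OsO4 (cat.), N-methylmorpholine N-oxide, acetone/H2O, rt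
Reagents that add atoms: N-methylmorpholine N-oxide (C[N+]1([O-])CCOCC1); water (O)
Why: Catalytic syn-dihydroxylation should take place on the α-face, away from the axial C10 methyl and the β side chain on C9, which sets 7α-OH and 8α-OH together; the terminal alkyne reacts much more slowly.

Step 12
Reactants: 18
Product: 19 15,16-dinorlabd-13-yne-7α,8α,19-triol
Conditions: LiAlH4, THF, 0 °C to rt
Reagents that add atoms: none
Why: Hydride reduction of the neopentyl ester to the C19 primary alcohol; no stereocentre is touched.

Step 13
Reactants: 19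
Product: 20 labda-13(16),14-diene-7α,8α,19-triol
Conditions: ethylene (1 atm), second-generation Grubbs catalyst RuCl2(=CHPh)(PCy3)(H2IMes) (5 mol%), toluene, 60 °C
Reagents that add atoms: ethylene (C=C)
Why: Cross enyne metathesis of a terminal alkyne with ethylene should give the 2-substituted buta-1,3-diene in one step; 19 holds no other alkene.

Step 14
Reactants: 20; 21 2-(diphenoxyphosphoryl)acetic acid
Product: 22 7α,8α-dihydroxylabda-13(16),14-dien-19-yl 2-(diphenoxyphosphoryl)acetate
Conditions: N,N'-dicyclohexylcarbodiimide, 4-(dimethylamino)pyridine (cat.), CH2Cl2, 0 °C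
Reagents that add atoms: none
Why: Steglich esterification; the primary C19 hydroxyl should react before the axial secondary C7 and the tertiary C8 hydroxyl.

Step 15
Reactants: 22; 23 4-[(tert-butyldimethylsilyl)oxy]benzaldehyde
Product: 24 7α,8α-dihydroxylabda-13(16),14-dien-19-yl (2Z)-3-{4-[(tert-butyldimethylsilyl)oxy]phenyl}prop-2-enoate
Conditions: NaI, 1,8-diazabicyclo[5.4.0]undec-7-ene, THF, −78 to 0 °C
Reagents that add atoms: none
Why: Z-selective Horner–Wadsworth–Emmons olefination, in which the diaryl phosphonate makes oxaphosphetane collapse fast so that the kinetic adduct should give the (Z)-cinnamate; the mild base should tolerate the free diol and the diene.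

Step 16
Reactants: 24
Product: 25 7α,8α-dihydroxylabda-13(16),14-dien-19-yl (2Z)-3-(4-hydroxyphenyl)prop-2-enoate
Conditions: Bu4NF, AcOH, THF, 0 °C
Reagents that add atoms: none
Why: Buffered fluoride cleavage of the aryl silyl ether, which should leave the (Z)-enoate ester and the diene intact.

**Compound list**

1 | ethyl 2-oxocyclohexane-1-carboxylate | CCOC(=O)C1CCCCC1=O | starting material
2 | D-valine tert-butyl ester | CC(C)[C@@H](N)C(=O)OC(C)(C)C | starting material
3 | ethyl 2-{[(2R)-1-tert-butoxy-3-methyl-1-oxobutan-2-yl]amino}cyclohex-1-ene-1-carboxylate | CCOC(=O)C1=C(N[C@H](C(C)C)C(=O)OC(C)(C)C)CCCC1 | intermediate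
4 | ethyl (1S)-2-{[(2R)-1-tert-butoxy-3-methyl-1-oxobutan-2-yl]imino}-1-methylcyclohexane-1-carboxylate (not isolated) | CCOC(=O)[C@@]1(C)CCCCC1=N[C@H](C(C)C)C(=O)OC(C)(C)C | intermediate
5 | ethyl (1S)-1-methyl-2-oxocyclohexane-1-carboxylate | CCOC(=O)[C@@]1(C)CCCCC1=O | intermediate
6 | ethyl (1S,3RS)-1,3-dimethyl-2-oxocyclohexane-1-carboxylate | CCOC(=O)[C@@]1(C)CCCC(C)C1=O | intermediate
7 | ethyl (1S,3RS)-1,3-dimethyl-2-methylidenecyclohexane-1-carboxylate | CCOC(=O)[C@@]1(C)CCCC(C)C1=C | intermediate
8 | pent-4-yn-1-ol | C#CCCCO | starting material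
9 | pent-4-ynal (not isolated) | C#CCCC=O | intermediate
10 | ethyl (2E)-2-methylhept-2-en-6-ynoate | C#CCC/C=C(\C)C(=O)OCC | intermediate
11 | (2E)-2-methylhept-2-en-6-ynoic acid | C#CCC/C=C(\C)C(=O)O | intermediate
12 | (2E)-2-methylhept-2-en-6-ynoyl chloride | C#CCC/C=C(\C)C(=O)Cl | intermediate
13 | ethyl (1S)-1,3-dimethyl-2-[(3E)-3-methyl-2-oxooct-3-en-7-yn-1-yl]cyclohex-2-ene-1-carboxylate (not isolated) | C#CCC/C=C(\C)C(=O)CC1=C(C)CCC[C@]1(C)C(=O)OCC | intermediate
14 | ethyl 7-oxo-15,16-dinorlabd-5-en-13-yn-19-oate (8α-methyl; 9α-H; 10β-methyl) | C#CCC[C@H]1[C@H](C)C(=O)C=C2[C@@](C)(C(=O)OCC)CCC[C@@]21C | intermediate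
15 | ethyl 7-oxo-15,16-dinorlabd-13-yn-19-oate (5α-H; 8α-methyl; 9α-H; 10β-methyl; not isolated) | C#CCC[C@H]1[C@H](C)C(=O)C[C@H]2[C@@](C)(C(=O)OCC)CCC[C@@]21C | intermediate
16 | ethyl 7α-hydroxy-15,16-dinorlabd-13-yn-19-oate (5α-H; 8α-methyl; 9α-H; 10β-methyl) | C#CCC[C@H]1[C@H](C)[C@H](O)C[C@H]2[C@@](C)(C(=O)OCC)CCC[C@@]21C | intermediate
17 | ethyl 15,16-dinorlabd-7-en-13-yn-19-oate (5α-H; 9α-H; 10β-methyl) | C#CCC[C@H]1C(C)=CC[C@H]2[C@@](C)(C(=O)OCC)CCC[C@@]21C | intermediate
18 | ethyl 7α,8α-dihydroxy-15,16-dinorlabd-13-yn-19-oate (5α-H; 8β-methyl; 9α-H; 10β-methyl) | C#CCC[C@H]1[C@](C)(O)[C@H](O)C[C@H]2[C@@](C)(C(=O)OCC)CCC[C@@]21C | intermediate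
19 | 15,16-dinorlabd-13-yne-7α,8α,19-triol | C#CCC[C@H]1[C@](C)(O)[C@H](O)C[C@H]2[C@@](C)(CO)CCC[C@@]21C | intermediate
20 | labda-13(16),14-diene-7α,8α,19-triol | C=CC(=C)CC[C@H]1[C@](C)(O)[C@H](O)C[C@H]2[C@@](C)(CO)CCC[C@@]21C | intermediate
21 | 2-(diphenoxyphosphoryl)acetic acid | OC(=O)CP(=O)(Oc1ccccc1)Oc1ccccc1 | starting material
22 | 7α,8α-dihydroxylabda-13(16),14-dien-19-yl 2-(diphenoxyphosphoryl)acetate | C=CC(=C)CC[C@H]1[C@](C)(O)[C@H](O)C[C@H]2[C@@](C)(COC(=O)CP(=O)(Oc3ccccc3)Oc3ccccc3)CCC[C@@]21C | intermediate
23 | 4-[(tert-butyldimethylsilyl)oxy]benzaldehyde | O=Cc1ccc(O[Si](C)(C)C(C)(C)C)cc1 | starting material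
24 | 7α,8α-dihydroxylabda-13(16),14-dien-19-yl (2Z)-3-{4-[(tert-butyldimethylsilyl)oxy]phenyl}prop-2-enoate | C=CC(=C)CC[C@H]1[C@](C)(O)[C@H](O)C[C@H]2[C@@](C)(COC(=O)/C=C\c3ccc(O[Si](C)(C)C(C)(C)C)cc3)CCC[C@@]21C | intermediate
25 | 7α,8α-dihydroxylabda-13(16),14-dien-19-yl (2Z)-3-(4-hydroxyphenyl)prop-2-enoate (CNP0254560.1) | C=CC(=C)CC[C@H]1[C@](C)(O)[C@H](O)C[C@H]2[C@@](C)(COC(=O)/C=C\c3ccc(O)cc3)CCC[C@@]21C | target

**Count and risks**

Total step count: 16. Longest linear sequence: 13 steps (steps 1–4 and 8–16).

Step 8 (proposed new method). The cascade may stall at the open ketone, close through C5 to a five-membered ring, drift through conjugation into a Nazarov closure, or show poor facial selectivity with respect to C4. Fallback with known chemistry, setting out from 7 and 12: the acylation is stopped at −78 °C with one equivalent of EtAlCl2 and the β,γ-unsaturated ketone 13 is isolated. Ring B is then closed by a hydrogen-atom-transfer-initiated radical conjugate cyclisation (Fe(acac)3, PhSiH3, EtOH/ethylene glycol, 60 °C): hydrogen is delivered to C5, the tertiary C10 radical adds 6-endo to C9 and the α-keto radical is reduced. This should give the saturated ketone 15 directly, with ring-fusion diastereomers to be separated, and the route is rejoined at 15 (second half of step 9). No compound outside the list arises (F0).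

Step 10. Regiocontrol of the elimination may be lost (removal of H-6β instead of H-8β), or substitution may compete. Fallback, setting out from 15 (isolated after the first half of step 9): thermodynamic enolisation toward the more substituted C8 and O-sulfonylation (Tf2O, 2,6-di-tert-butyl-4-methylpyridine, CH2Cl2) should give ethyl 7-(trifluoromethanesulfonyloxy)-15,16-dinorlabd-7-en-13-yn-19-oate F1. Palladium-catalysed formate reduction (Pd(OAc)2, PPh3, Bu3N, HCO2H, N,N-dimethylformamide, 60 °C) then gives the Δ7 alkene, and the route is rejoined at 17.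

Step 9. Electron transfer may go too far (attack on the ester or the alkyne, reduction of the ketone before the quench), or protonation at C5 may lack face selectivity. Fallback, setting out from 14: a metal-hydride hydrogen-atom-transfer conjugate reduction (Mn(dpm)3 with dpm = 2,2,6,6-tetramethylheptane-3,5-dionate, PhSiH3, i-PrOH, rt) should give the trans-fused ketone 15 without dissolving metal. LiBH(sec-Bu)3 then gives the 7α-alcohol and the route is rejoined at 16. No compound outside the list arises (F0).

Further compounds
F0 | step 8 | none | none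
F1 | step 10 | ethyl 7-(trifluoromethanesulfonyloxy)-15,16-dinorlabd-7-en-13-yn-19-oate (5α-H; 9α-H; 10β-methyl) | C#CCC[C@H]1C(C)=C(OS(=O)(=O)C(F)(F)F)C[C@H]2[C@@](C)(C(=O)OCC)CCC[C@@]21C
F0 | step 9 | none | none
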